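# Proposed synthesis of (−)-cubebininolide (13)

## Analysis of the target

(−)-Cubebininolide (13) is a dibenzylbutyrolactone lignan. It has one oxolan-2-one ring, O1–C2(=O)–C3–C4–C5, with a 3,4,5-trimethoxybenzyl group on C3 and another on C4. C3 and C4 are the only stereocentres; both are R, and the two arylmethyl arms are trans on the ring. C3 lies next to the lactone carbonyl and can be epimerised, and the trans arrangement is the more stable one, so C3 can be settled by equilibration. C4 is flanked only by CH2 groups, cannot be corrected later, and must be installed with absolute control. The lactone is sensitive to hydroxide and hard nucleophiles. The six aryl methyl ethers and the electron-rich rings rule out strong Lewis acids and oxidants. Apart from the oxidation levels of C2 and C5 the skeleton is symmetric about the C3–C4 bond, so routes through C2-symmetric succinates must later tell two identical carboxyl groups apart. The strategy rests on the C4 arm: its CH2 can be read as the methylene of a cyclopropane fused across C3 and C4, as in the 3-oxabicyclo[3.1.0]hexan-2-one 5. An ester on C3 then makes that ring an acceptor for an aryl nucleophile.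

## Retrosynthetic reasoning

**13 from 10.** A methoxycarbonyl group is added back onto C3, which makes C3 a malonate-type carbon. This costs one step in the forward direction (Krapcho demethoxycarbonylation through 11 and 12). In return the same ester activates the cyclopropane of the precursor and stabilises the enolate that is to be benzylated. The configuration of C3 in 10 is free, because C3 passes through a planar enolate and ends in the trans lactone by thermodynamic preference.

**10 from 5, 7 and 8.** Two bonds are cut: the aryl–CH2 bond of the C4 arm and the C3–CH2 bond of the C3 arm. Cutting the C4 arm at aryl–CH2, and not at C4–CH2, leaves C4 untouched and turns the arm's CH2 into the methylene of the fused cyclopropane in 5. The aryl group then comes from a simple Grignard reagent, 7. The C3 arm is cut as an enolate alkylation with 8. In the forward direction a copper-catalysed homoconjugate addition must open the cyclopropane only at its CH2 and avoid the carbonyl groups. The enolate 9 set free must then be benzylated at carbon in the same flask. Both arms thus come from trimethoxyphenyl building blocks in a single three-component operation.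

**5 from 1 and 2.** The cyclopropane and the lactone are cut back to a malonate carbon acting twice as a nucleophile and to a three-carbon unit that is electrophilic at two carbons and carries the lactone oxygen. This is the alkoxide-mediated cascade of 2 with 1 through 3 and 4. It closes both rings and transfers the single stereocentre of 1 to C5 of 5, which later becomes C4 of the target.

**7 from 6.** The carbon–magnesium bond is cut back to the aryl bromide 6 by direct magnesium insertion.

## Alternatives that were turned down

**Alternative 1:** Both aryl–CH2 bonds are disconnected at once, back to a C2-symmetric dimethylsuccinic diamide. In the forward direction (2R,3R)-2,3-dimethyl-N1,N4-bis[2-(methylthio)phenyl]succinamide A1 is arylated at both methyl groups by 5-iodo-1,2,3-trimethoxybenzene A2 under Pd(OAc)2 and AgOAc, giving (2R,3R)-N1,N4-bis[2-(methylthio)phenyl]-2,3-bis(3,4,5-trimethoxybenzyl)succinamide A3.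
- For: both stereocentres are present from the start in the right relationship, and one catalytic operation attaches both rings. The thioether anilide directing group favours a single arylation per methyl group.
- Against: the two stereocentres are alpha to amide carbonyls. They must survive a hot, acetate-buffered palladation and then the cleavage of two robust secondary anilides, and both can epimerise them. The arylation must go to completion at both ends, and it uses stoichiometric silver. After the key step the anilides must be removed, and one of two identical carboxyl groups must be reduced and lactonised, usually through the cyclic anhydride. That makes about six steps from a costly chiral diacid derivative.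
- Comparison: this alternative is stronger on the C3/C4 relationship, which is never in doubt. The chosen route relies on the trans preference of the lactone for C3. In return it uses no auxiliary, builds the lactone oxidation pattern in from the start, uses a cheap source of chirality, and needs four steps.

**Alternative 2:** The bonds from C3 and C4 to their benzylic carbons are disconnected, with a sulfur atom temporarily bridging the two benzylic carbons. On heating, bis[(3,4,5-trimethoxyphenyl)(trimethylsilyl)methyl] sulfoxide A4 releases a 1,3-diaryl thiocarbonyl ylide (sila-Pummerer rearrangement, then 1,3-elimination). The ylide adds to dimenthyl fumarate A5 (whichever enantiomer leads to the 3R,4R series) and gives dimenthyl (3R,4R)-2,5-bis(3,4,5-trimethoxyphenyl)thiolane-3,4-dicarboxylate A6. Raney Ni then removes the sulfur.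
- For: the cycloaddition is suprafacial, so the trans relationship of the fumarate is carried over without fail. Both carbon–carbon bonds form in one step, and the symmetric dipole raises no regiochemical question.
- Against: the absolute configuration depends on remote menthyl esters distinguishing the two faces of an unchelated fumarate, which is a weak control element. The dipole precursor needs several steps. The two stereocentres next to sulfur are formed as mixtures and then destroyed. Desulfurisation needs a large excess of nickel. The hindered menthyl esters must be cleaved without epimerisation before one carboxyl group can be reduced.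
- Comparison: this alternative is at least as good on relative configuration. The chosen route is firmer on absolute configuration, since C4 comes from a stereospecific substitution on 1, and it is roughly half as long.

**Alternative 3:** The C2–C3 and C4–C5 bonds are disconnected, back to (E)-1,4-bis(3,4,5-trimethoxyphenyl)but-2-ene A7. The alkene, two carbon monoxide and two methanol combine under Pd(O2CCF3)2, a chiral bis(oxazoline) ligand and benzoquinone. Two ester groups add syn and give dimethyl (2R,3R)-2,3-bis(3,4,5-trimethoxybenzyl)succinate A8.
- For: this is a catalytic asymmetric step that sets both stereocentres from an achiral, symmetric alkene, with the right relative configuration from syn addition to an E-alkene. On atom economy and on use of chirality it is the strongest of the four strategies.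
- Against: A7 is an unactivated 1,2-dialkyl alkene whose allylic hydrogens are also benzylic. The alkylpalladium intermediates can therefore undergo beta-hydride elimination towards styrenes or allylic activation before the second carbonylation. Face selection on an alkene that carries only arylmethyl groups is uncertain. A8 still needs hydrolysis, anhydride formation and reduction to reach the lactone, and A7 itself takes about two steps.
- Comparison: the chosen route gives up catalytic enantioinduction. In exchange, every bond-forming event belongs to an established reaction class, C4 is secured from the chiral pool, and the sequence is shorter.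

Key step: step 3

Remark: 10 is drawn as the 3R epimer expected from benzylation anti to the C4 arm; the route does not depend on this, because C3 is re-formed in step 4.

## Route

**Step 1**
Reactants: 1 (R)-epichlorohydrin [(2R)-2-(chloromethyl)oxirane]; 2 dimethyl malonate
Product: 5 methyl (1S,5R)-2-oxo-3-oxabicyclo[3.1.0]hexane-1-carboxylate, via epoxide malonate 3 (not isolated), via cyclopropylmethanolate 4 (not isolated)
Conditions: NaOMe (1.1 equiv), MeOH, 0 °C → reflux
Reagents that add atoms: none
Why: Malonate alkylation cascade: the sodium enolate of 2 opens the epoxide of 1 at its CH2, the alkoxide displaces chloride to give the transposed epoxide 3, and the re-formed malonate anion closes the cyclopropane by 3-exo-tet attack on the epoxide CH with inversion to give 4, which lactonises onto the cis ester. C5 follows from this single inversion at the stereocentre of 1, and C1 is fixed because only a cis-fused lactone can form; methoxide with the methyl ester makes transesterification degenerate.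

**Step 2**
Reactants: 6 5-bromo-1,2,3-trimethoxybenzene
Product: 7 (3,4,5-trimethoxyphenyl)magnesium bromide (THF solution, titrated before use)
Conditions: Mg turnings, I2 (cat.), THF, reflux
Reagents that add atoms: magnesium, [Mg]
Why: Grignard reagent formation by insertion of magnesium into the aryl C–Br bond; the methoxy groups are inert and no stereocentre is involved.

**Step 3**
Reactants: 5 methyl (1S,5R)-2-oxo-3-oxabicyclo[3.1.0]hexane-1-carboxylate; 7 (3,4,5-trimethoxyphenyl)magnesium bromide; 8 3,4,5-trimethoxybenzyl bromide [5-(bromomethyl)-1,2,3-trimethoxybenzene]
Product: 10 methyl (3R,4R)-2-oxo-3,4-bis(3,4,5-trimethoxybenzyl)oxolane-3-carboxylate, via bromomagnesium enolate 9 (not isolated)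
Conditions: 7 (1.1 equiv) added to 5, CuI (10 mol %), THF, −30 °C; then DMPU, 8 (1.3 equiv), −30 °C → rt
Reagents that add atoms: none
Why: The aryl group passes from magnesium to monovalent copper, and the aryl copper species attacks the unsubstituted cyclopropane carbon C6 of 5 in SN2 fashion with cleavage of the C1–C6 bond, a homoconjugate addition driven by release of ring strain and by the doubly stabilised enolate that leaves. The closest known reaction type is the CuI-catalysed opening of cyclopropane-1,1-dicarbonyl compounds, this bicyclic lactone ester included, by Grignard reagents, combined with the alkylation of malonate-type enolates. No ring is closed; the cyclopropane opens and the lactone stays intact. C5 of 5 is not a reacting centre and becomes C4 of the lactone with its R configuration unchanged. Attack at C6 and not at the ring-fusion carbon C5 is secured by the primary against tertiary substitution, and addition to the ester or lactone carbonyl is held back by copper catalysis at −30 °C and slow addition of 7. Enolate 9 is then benzylated at carbon by 8 once DMPU has loosened the magnesium chelate, the soft benzylic bromide favouring C- over O-alkylation. The new quaternary centre C3 is controlled by the C4 arm, the electrophile entering anti to it to give the 3R epimer drawn; this selectivity is not critical, because C3 is re-set in step 4.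

**Step 4**
Reactants: 10 methyl (3R,4R)-2-oxo-3,4-bis(3,4,5-trimethoxybenzyl)oxolane-3-carboxylate
Product: 13 (3R,4R)-3,4-bis(3,4,5-trimethoxybenzyl)oxolan-2-one [(−)-cubebininolide], via lithium carboxylate 11 (not isolated), via lithium enolate 12 (not isolated)
Conditions: LiCl, DMSO–H2O, 150 °C
Reagents that add atoms: none
Why: Krapcho demethoxycarbonylation: chloride attacks the ester methyl group in SN2 fashion to give carboxylate 11, which loses carbon dioxide to give enolate 12, and water protonates it at C3. C3 is set under thermodynamic control, since the alpha hydrogen of the product exchanges under the hot, mildly basic conditions and the trans-3,4-disubstituted lactone is the more stable epimer. C4 is not touched, and the aryl methyl ethers are not activated towards chloride.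

## Compound list

1 | (R)-epichlorohydrin [(2R)-2-(chloromethyl)oxirane] | ClC[C@H]1CO1 | starting material
2 | dimethyl malonate | COC(=O)CC(=O)OC | starting material
3 | dimethyl 2-{[(2R)-oxiran-2-yl]methyl}propanedioate | COC(=O)C(C[C@@H]1CO1)C(=O)OC | intermediate (not isolated)
4 | sodium [(1R)-2,2-bis(methoxycarbonyl)cyclopropyl]methanolate | COC(=O)C1(C(=O)OC)C[C@H]1C[O-].[Na+] | intermediate (not isolated)
5 | methyl (1S,5R)-2-oxo-3-oxabicyclo[3.1.0]hexane-1-carboxylate | COC(=O)[C@]12C[C@H]1COC2=O | intermediate
6 | 5-bromo-1,2,3-trimethoxybenzene | COc1cc(Br)cc(OC)c1OC | starting material
7 | (3,4,5-trimethoxyphenyl)magnesium bromide | COc1cc([Mg]Br)cc(OC)c1OC | intermediate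
8 | 3,4,5-trimethoxybenzyl bromide [5-(bromomethyl)-1,2,3-trimethoxybenzene] | COc1cc(CBr)cc(OC)c1OC | starting material
9 | bromomagnesium enolate of methyl (4R)-2-oxo-4-(3,4,5-trimethoxybenzyl)oxolane-3-carboxylate | COC(=O)C1=C(O[Mg]Br)OC[C@@H]1Cc1cc(OC)c(OC)c(OC)c1 | intermediate (not isolated)
10 | methyl (3R,4R)-2-oxo-3,4-bis(3,4,5-trimethoxybenzyl)oxolane-3-carboxylate | COC(=O)[C@@]1(Cc2cc(OC)c(OC)c(OC)c2)[C@@H](Cc2cc(OC)c(OC)c(OC)c2)COC1=O | intermediate
11 | lithium (3R,4R)-2-oxo-3,4-bis(3,4,5-trimethoxybenzyl)oxolane-3-carboxylate | [Li+].[O-]C(=O)[C@@]1(Cc2cc(OC)c(OC)c(OC)c2)[C@@H](Cc2cc(OC)c(OC)c(OC)c2)COC1=O | intermediate (not isolated)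
12 | lithium (4R)-3,4-bis(3,4,5-trimethoxybenzyl)-4,5-dihydrofuran-2-olate | [Li+].[O-]C1=C(Cc2cc(OC)c(OC)c(OC)c2)[C@@H](Cc2cc(OC)c(OC)c(OC)c2)CO1 | intermediate (not isolated)
13 | (3R,4R)-3,4-bis(3,4,5-trimethoxybenzyl)oxolan-2-one, (−)-cubebininolide | COc1cc(C[C@H]2COC(=O)[C@@H]2Cc2cc(OC)c(OC)c(OC)c2)cc(OC)c1OC | target

## Step count and risks

Total step count: 4. Longest linear sequence: 3 steps (1 → 5 → 10 → 13, steps 1, 3 and 4); step 2 is a one-step side branch.

**Step 3 (key step).**
- Risk: slow C-benzylation of the chelated, doubly stabilised magnesium enolate 9 is the most likely failure. Copper-mediated coupling of leftover 7 with 8, O-alkylation, or simple protonation on work-up could then take over. Carbonyl addition of 7 during the opening is less likely.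
- Fallback (sets out from 5, 7 and 8; rejoins at 13): the two bond formations are separated, and the ester is removed before the second one. The opening of 5 with 7 and catalytic CuI is run as above, but enolate 9 is quenched with aqueous NH4Cl. This should give methyl (4R)-2-oxo-4-(3,4,5-trimethoxybenzyl)oxolane-3-carboxylate F1 as a mixture of C3 epimers. Demethoxycarbonylation with LiCl in wet DMSO at 140 °C should then give (4R)-4-(3,4,5-trimethoxybenzyl)oxolan-2-one F2. Deprotonation with LiN(SiMe3)2 in THF at −78 °C gives lithium (4R)-4-(3,4,5-trimethoxybenzyl)-4,5-dihydrofuran-2-olate F3. This enolate is alkylated by 8 anti to the C4 arm, so the trans lactone 13 should form directly under kinetic control. The fallback costs one more step.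

**Step 4.**
- Risk: dealkoxycarbonylation at the congested quaternary carbon may be incomplete at a temperature the molecule tolerates. On prolonged heating, nucleophilic cleavage of aryl methyl ethers or opening of the lactone at C5 by chloride could set in. Protonation of enolate 12 from the face away from the C4 arm is kinetically cis-selective, so incomplete equilibration would leave some cis epimer.
- Fallback (sets out from 10; rejoins at 13): a hydrolytic route. KOH in aqueous MeOH at reflux should cleave the methyl ester and open the lactone, giving dipotassium 2-[(2R)-1-hydroxy-3-(3,4,5-trimethoxyphenyl)propan-2-yl]-2-(3,4,5-trimethoxybenzyl)propanedioate F4. Acidification with HCl re-closes the lactone and should give (4R)-2-oxo-3,4-bis(3,4,5-trimethoxybenzyl)oxolane-3-carboxylic acid F5, as either C3 epimer. Heating F5 in toluene at reflux should bring about decarboxylation through the enol. A final treatment with DBU in toluene equilibrates C3 to the trans lactone 13.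

**Step 1.**
- Risk: enantiomeric purity can erode, because direct displacement of chloride by the malonate anion, instead of epoxide opening, leads into the mirror-image series. Double alkylation of the malonate is a secondary risk.
- Fallback (sets out from 2; rejoins at 3 and from there at 5): the electrophile is changed so that direct displacement is the only pathway. (R)-Glycidol F6 with Tf2O and pyridine in CH2Cl2 at −30 °C should give [(2S)-oxiran-2-yl]methyl trifluoromethanesulfonate F7. The sodium enolate of 2 (NaH, THF) displaces the triflate at low temperature without touching the epoxide and gives the same epoxide 3. On warming with a second equivalent of base, 3 closes through 4 to 5 as in step 1.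

**Step 2.**
- Risk: sluggish initiation and Wurtz-type homocoupling of the electron-rich aryl bromide would give a reagent of uncertain titre and upset the stoichiometry of step 3.
- Fallback (sets out from 6; rejoins at 7): bromine–lithium exchange with n-BuLi in THF at −78 °C to (3,4,5-trimethoxyphenyl)lithium F8, followed by transmetalation with MgBr2·OEt2 to give 7.

## Further compounds

F1 | step 3 | methyl (4R)-2-oxo-4-(3,4,5-trimethoxybenzyl)oxolane-3-carboxylate (C3 epimers) | COC(=O)C1C(=O)OC[C@@H]1Cc1cc(OC)c(OC)c(OC)c1
F2 | step 3 | (4R)-4-(3,4,5-trimethoxybenzyl)oxolan-2-one | O=C1C[C@@H](Cc2cc(OC)c(OC)c(OC)c2)CO1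
F3 | step 3 | lithium (4R)-4-(3,4,5-trimethoxybenzyl)-4,5-dihydrofuran-2-olate | [Li+].[O-]C1=C[C@@H](Cc2cc(OC)c(OC)c(OC)c2)CO1
F4 | step 4 | dipotassium 2-[(2R)-1-hydroxy-3-(3,4,5-trimethoxyphenyl)propan-2-yl]-2-(3,4,5-trimethoxybenzyl)propanedioate | [K+].[K+].[O-]C(=O)C(Cc1cc(OC)c(OC)c(OC)c1)(C([O-])=O)[C@@H](Cc1cc(OC)c(OC)c(OC)c1)CO
F5 | step 4 | (4R)-2-oxo-3,4-bis(3,4,5-trimethoxybenzyl)oxolane-3-carboxylic acid (C3 epimers) | OC(=O)C1(Cc2cc(OC)c(OC)c(OC)c2)[C@@H](Cc2cc(OC)c(OC)c(OC)c2)COC1=O
F6 | step 1 | (R)-glycidol [(2R)-oxiran-2-ylmethanol] | OC[C@@H]1CO1
F7 | step 1 | [(2S)-oxiran-2-yl]methyl trifluoromethanesulfonate | O=S(=O)(OC[C@@H]1CO1)C(F)(F)F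
F8 | step 2 | (3,4,5-trimethoxyphenyl)lithium | [Li]c1cc(OC)c(OC)c(OC)c1
A1 | alternative 1 | (2R,3R)-2,3-dimethyl-N1,N4-bis[2-(methylthio)phenyl]succinamide | C[C@@H](C(=O)Nc1ccccc1SC)[C@@H](C)C(=O)Nc1ccccc1SC
A2 | alternative 1 | 5-iodo-1,2,3-trimethoxybenzene | COc1cc(I)cc(OC)c1OC
A3 | alternative 1 | (2R,3R)-N1,N4-bis[2-(methylthio)phenyl]-2,3-bis(3,4,5-trimethoxybenzyl)succinamide | COc1cc(C[C@@H](C(=O)Nc2ccccc2SC)[C@@H](Cc2cc(OC)c(OC)c(OC)c2)C(=O)Nc2ccccc2SC)cc(OC)c1OC
A4 | alternative 2 | bis[(3,4,5-trimethoxyphenyl)(trimethylsilyl)methyl] sulfoxide | COc1cc(C([Si](C)(C)C)S(=O)C([Si](C)(C)C)c2cc(OC)c(OC)c(OC)c2)cc(OC)c1OC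
A5 | alternative 2 | dimenthyl fumarate (one enantiomer; menthyl groups drawn without their configuration here and in A6) | O=C(OC1CC(C)CCC1C(C)C)/C=C/C(=O)OC1CC(C)CCC1C(C)C
A6 | alternative 2 | dimenthyl (3R,4R)-2,5-bis(3,4,5-trimethoxyphenyl)thiolane-3,4-dicarboxylate | O=C(OC1CC(C)CCC1C(C)C)[C@@H]1C(c2cc(OC)c(OC)c(OC)c2)SC(c2cc(OC)c(OC)c(OC)c2)[C@H]1C(=O)OC1CC(C)CCC1C(C)C
A7 | alternative 3 | (E)-1,4-bis(3,4,5-trimethoxyphenyl)but-2-ene | COc1cc(C/C=C/Cc2cc(OC)c(OC)c(OC)c2)cc(OC)c1OC
A8 | alternative 3 | dimethyl (2R,3R)-2,3-bis(3,4,5-trimethoxybenzyl)succinate | COC(=O)[C@H](Cc1cc(OC)c(OC)c(OC)c1)[C@@H](Cc1cc(OC)c(OC)c(OC)c1)C(=O)OC
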